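In a one-step world, G + J → X + D with 18.0 mM of J against 15 mM of G, G runs smoothly down to its end and L has no say. The steps thought possible here add J + X ⇌ Q, X + L ⇌ Z and D ⇌ E.

in all of them: G 15 mM

|  | J | L | remark | time |
|---|---|---|---|---|
| south-east | 18 mM | 4.3 mM | run made earlier |  |
| north | 18 mM | 14 mM | run made earlier |  |
| Friday's | 18.0 mM | 11.0 mM |  | 6.0 h |
| Thursday's | 18.0 mM | 17.0 mM |  | 6.0 h |
| Sunday's | 18.0 mM | 7.50 mM |  | 6.0 h |

| run | time / h | G / % | D / % |
|---|---|---|---|
| south-east | 0.250 | 45.0 | 48.5 |
| south-east | 0.417 | 40.4 | 46.9 |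
| south-east | 0.833 | 36.0 | 40.8 |
| south-east | 1.50 | 30.0 | 31.2 |
| south-east | 3.00 | 24.1 | 22.2 |
| north | 0.250 | 44.8 | 49.3 |
| north | 0.417 | 39.3 | 48.1 |
| north | 0.833 | 32.6 | 41.6 |
| north | 1.50 | 24.1 | 36.5 |
| north | 3.00 | 13.2 | 27.1 |

(standard deviation of a reading: 0.5 percentage points)

* part of the G that has reacted at the end, Friday's
* part of the G that has reacted at the end, Thursday's
* part of the G that has reacted at the end, Sunday's
* what raising the concentration of L from its lowest to its highest value here does to the part of the G that has reacted (changes below 5 percentage points count as none) (no change / it rises / it falls)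

- steps thought possible: G + J -> X + D; J + X <-> Q; X + L <-> Z; D <-> E

Take the runs in slow motion. In the first instants G + J is the step you see: at 0.250 h the south-east run, with 4.3 mM of L, has 45.0 % of G left and the north run, with 14 mM, has 44.8 %, a gap of 0.2 percentage points. Then G slows. Suppose each X made is held at once by J as Q: every portion x of G reacted then costs J twice, and free J nears nil at x = 9.00 mM, or 60.0 % of the G, close to the bend the readings show at 0.417 h, with G at 40.4 % and 39.3 %.

Past the bend, L takes X as Z and hands J back. With all X held and free J and L near nil: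

x = Q + Z, and J charged = x + Q

ceiling x_c = (J charged + L charged)/2

This ceiling, the amount of G reacted up to which all the X can stay held as Q or Z, beyond which free X has to stand in the flask, is 14.5 mM for Friday's and 12.8 mM for Sunday's, and for Thursday's 17.5 mM, above the G charged. The south-east run's ceiling is 74.3 % and it reads 75.9 % reacted at 3.00 h, with G still falling from 30.0 % at 1.50 h, so that run has passed its ceiling, which is a bend and not a stop; I therefore put Sunday's, as a low estimate, at its own ceiling plus the same excess, 86.6 %.

Above the ceiling's reach, time counts. I extend the north run's tail: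

k = ln(24.1 %/13.2 %)/(3.00 h − 1.50 h) = 0.401 h⁻¹

reacted at 6.0 h: 96.0 %

Thursday's, with more L than the north run, gets at least that. Friday's, interpolated in L, gets 91.7 %. The trend rises, by some 9.4 points.

The forecast gives 87 %, 92 % and 95.5 %, it rises, above mine on Sunday's, holding that “L hardly matters early but controls the slow tail”.

The flask gives 87.2 % for Sunday's, 92.7 % for Friday's and 97.3 % for Thursday's: it rises, by 10 points.

    G + J → X + D (k = 0.150 M⁻¹ s⁻¹)
    J + X ⇌ Q, settled at all times (K = 29000 M⁻¹)
    X + L ⇌ Z (K = 1.10 × 10⁵ M⁻¹, k = 0.390 M⁻¹ s⁻¹)
    D ⇌ E (K = 3.70, k = 2.10 × 10⁻⁴ s⁻¹)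

At 6.00 h Friday's holds 9.86 mM of Z with 10.3 % of its L free, and its 92.7 % stands below its ceiling of 96.7 %. The neighbour charged with 38 mM of G, its other charges as Friday's, has the same ceiling of 14.5 mM, which is 38.2 % of its G. It gives 42.9 % with 3.64 mM of X free at 6.00 h, and the ceiling plus half of that free X comes to 42.9 %.

The runs were generated by integration with constants of no real substance, noise included.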